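The route rests on cutting pyranone ring C of the 4-methoxyphenyl-bearing flavanone at O1–C2 and C4–C4a. Ring A offers O1 and C4a as ortho neighbours, so it enters as an O,C-dianion, while C2–C3–C4 arrives as an α-anisylidene acyl unit. Because C4 and the oxygen on C4'' stand 1,4 to each other across the C3–C3'' bond, C4 is stored as the carbonyl of a temporary γ-lactone fused to the second, already trans-configured chroman. In one operation the aryllithium opens this lactone (C4–C4a) and the freed ortho-phenol closes onto the enone (O1–C2) with kinetic protonation at C3, so that either alkene geometry is funnelled into the cis-2,3 flavanone. Oxidation and hydrogenolysis finish the synthesis.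

Key step: step 7

Numbering: unprimed locants (rings A, B, C) belong to the flavanone that carries the 4-methoxyphenyl group, doubly primed locants to the flavanone that carries the 4-hydroxyphenyl group; Bn = benzyl. Compound 1 is the commercial 2'-hydroxy-4',6'-dibenzyloxyacetophenone.

In step 3 the amine enantiomer is chosen so that the salt of the (2R,3S)-acid is the less soluble one.

Step 1
Reactants: 1 1-[2,4-bis(benzyloxy)-6-hydroxyphenyl]ethanone; 2 ethyl bromoacetate
Product: 3 ethyl 4-[2,4-bis(benzyloxy)-6-hydroxyphenyl]-4-oxobutanoate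
Conditions: LiN(iPr)2 (2.2 equiv), THF, −78 °C; then 2, −78 → 0 °C; 1 M HCl work-up
Reagents that add atoms: none
Why: Two equivalents of base give the phenoxide–enolate dianion, whose carbon terminus is alkylated by the bromoacetate (enolate alkylation), while the chelated lithium phenoxide stays unreactive at low temperature; no stereocentre is formed.

Step 2
Reactants: 3 ethyl 4-[2,4-bis(benzyloxy)-6-hydroxyphenyl]-4-oxobutanoate; 4 4-(benzyloxy)benzaldehyde
Product: 6 racemic trans-2-[5,7-bis(benzyloxy)-2-(4-benzyloxyphenyl)-4-oxochroman-3-yl]acetic acid (2R,3S/2S,3R), via chalcone acid 5 (not isolated)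
Conditions: KOtBu (3 equiv), tBuOH/THF, 0 °C → rt; then AcOH, NaOAc, EtOH, 78 °C
Reagents that add atoms: none
Why: A Stobbe-type aldol condensation at the ketone methylene (the aldolate lactonises on the ester and E1cB opening gives chalcone acid 5) is followed by 6-endo-trig oxa-Michael closure of the ortho-phenol with the carboxylate kept ionised; C2'' and C3'' form as the racemic trans (diequatorial) pair because ring closure and enolisation are reversible under the acetate buffer.

Step 3
Reactants: 6 racemic trans-2-[5,7-bis(benzyloxy)-2-(4-benzyloxyphenyl)-4-oxochroman-3-yl]acetic acid; 7 1-phenylethylamine (enantiomer crystallising with the (2R,3S)-acid)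
Product: 8 1-phenylethylammonium 2-[(2R,3S)-5,7-bis(benzyloxy)-2-(4-benzyloxyphenyl)-4-oxochroman-3-yl]acetate
Conditions: 7 (1.0 equiv), EtOH, 70 → 5 °C; two recrystallisations from EtOH
Reagents that add atoms: none
Why: Classical resolution through diastereomeric ammonium carboxylate salts fixes the absolute configuration of C2'' and C3''; the acid left in the mother liquor can be racemised through chalcone 5 (base, then acetate) and recycled.

Step 4
Reactants: 8 1-phenylethylammonium 2-[(2R,3S)-5,7-bis(benzyloxy)-2-(4-benzyloxyphenyl)-4-oxochroman-3-yl]acetate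
Product: 11 (3aS,4R,9bR)-7,9-bis(benzyloxy)-4-(4-benzyloxyphenyl)-3a,9b-dihydro-4H-furo[3,2-c]chromen-2(3H)-one, via free acid 9 (not isolated), via hydroxy acid 10 (not isolated)
Conditions: 1 M HCl, EtOAc; NaBH4 (3 equiv), THF/EtOH, 0 °C; AcOH; then EDC·HCl, DMAP (cat.), CH2Cl2, 0 °C → rt
Reagents that add atoms: none
Why: After release of the acid the small hydride should add axially to the chromanone carbonyl, as in the reduction of trans-dihydroflavonols to 2,3-trans-3,4-trans diols, to give the all-equatorial 4''R alcohol (substrate control), and carbodiimide lactonisation with retention closes the trans-fused γ-lactone that masks the C4'' ketone and activates the future C3.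

Step 5
Reactants: 11 (3aS,4R,9bR)-7,9-bis(benzyloxy)-4-(4-benzyloxyphenyl)-3a,9b-dihydro-4H-furo[3,2-c]chromen-2(3H)-one; 12 4-methoxybenzaldehyde
Product: 15 (3E,3aS,4R,9bR)-7,9-bis(benzyloxy)-4-(4-benzyloxyphenyl)-3-(4-methoxybenzylidene)-3a,9b-dihydro-4H-furo[3,2-c]chromen-2(3H)-one, via lithium aldolate 13 (not isolated), via mesylate 14 (not isolated)
Conditions: LiN(iPr)2 (1.1 equiv), THF, −78 °C; 12; MsCl (1.2 equiv), −78 → 0 °C; DBU (2 equiv), rt
Reagents that add atoms: none
Why: Aldol addition of the lactone lithium enolate, mesylation of the aldolate in the flask and DBU-induced E1cB elimination should give the conjugated (E)-arylidene lactone, the standard alkylidenation of γ-butyrolactones; the ring stereocentres are untouched and the alkene geometry does not matter later.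

Step 6
Reactants: 16 3,5-bis(benzyloxy)phenol
Product: 17 2-bromo-3,5-bis(benzyloxy)phenol
Conditions: NBS (1.0 equiv), iPr2NH (10 mol %), CH2Cl2, −78 → 0 °C
Reagents that add atoms: N-bromosuccinimide, O=C1CCC(=O)N1Br
Why: Amine-mediated ortho-selective electrophilic bromination of a phenol, in which the N-bromoamine is delivered through hydrogen bonding to the hydroxyl, should place bromine between OH and OBn and not para to OH.

Step 7
Reactants: 15 (3E,3aS,4R,9bR)-7,9-bis(benzyloxy)-4-(4-benzyloxyphenyl)-3-(4-methoxybenzylidene)-3a,9b-dihydro-4H-furo[3,2-c]chromen-2(3H)-one; 17 2-bromo-3,5-bis(benzyloxy)phenol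
Product: 20 (2S,3S)-5,7-bis(benzyloxy)-3-[(2R,3R,4R)-5,7-bis(benzyloxy)-2-(4-benzyloxyphenyl)-4-hydroxychroman-3-yl]-2-(4-methoxyphenyl)chroman-4-one, via dilithiated phenoxide 18 (not isolated), via hydroxy enone 19 (not isolated)
Conditions: 17, nBuLi (2.1 equiv), THF, −78 °C; 15, −78 → −30 °C; AcOH (2.1 equiv); then Et3N (0.3 equiv), MeOH, 0 → 20 °C
Reagents that add atoms: none
Why: Deprotonation and bromine–lithium exchange turn 17 into the ortho-lithiated lithium phenoxide 18, whose carbanion adds to the strained trans-fused lactone carbonyl of 15 (C4–C4a) and opens it to the 2-hydroxyaryl enone 19, and after the acetic acid quench the weak base lets the freed ortho-phenol close onto C2 in a 6-endo-trig oxa-Michael addition (O1–C2). The closest known reaction types are the acylation of ortho-lithiophenoxides by lactones and the amine-mediated cyclisation of ortho-hydroxyaryl α-substituted enones to cis-2,3-disubstituted chromanones. The step is stereoconvergent, because both alkene isomers of 19 lead to the same ring C enol and the reversible ring closure lets C2 adjust before the enol is protonated. C3 is set by kinetic protonation anti to the pseudoaxial 2-anisyl group, which gives the cis-2,3 relation, and its face is chosen by C3'': with C3''–H eclipsing the enol double bond (minimal A(1,3) strain) the 4''-hydroxyl lies over one face and should relay the proton to it, which corresponds to 3S and hence 2S. The selectivities needed are carbon before oxygen acylation (secured by the carbon–lithium bond next to the phenoxide and by the benzyl ethers on the other two oxygens), carbonyl addition over γ-deprotonation (low temperature, strained lactone) and cis over trans (short contact with weak base at or below 20 °C).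

Step 8
Reactants: 20 (2S,3S)-5,7-bis(benzyloxy)-3-[(2R,3R,4R)-5,7-bis(benzyloxy)-2-(4-benzyloxyphenyl)-4-hydroxychroman-3-yl]-2-(4-methoxyphenyl)chroman-4-one
Product: 21 (2S,3S)-5,7-bis(benzyloxy)-3-[(2R,3S)-5,7-bis(benzyloxy)-2-(4-benzyloxyphenyl)-4-oxochroman-3-yl]-2-(4-methoxyphenyl)chroman-4-one
Conditions: Dess–Martin periodinane (1.5 equiv), NaHCO3, CH2Cl2, 0 °C → rt
Reagents that add atoms: none
Why: Dess–Martin oxidation of the secondary benzylic alcohol under bicarbonate buffer restores the C4'' ketone without a base strong enough to epimerise C3 of the cis flavanone; C3'' becomes enolisable but already holds the thermodynamically preferred trans relation to C2''.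

Step 9
Reactants: 21 (2S,3S)-5,7-bis(benzyloxy)-3-[(2R,3S)-5,7-bis(benzyloxy)-2-(4-benzyloxyphenyl)-4-oxochroman-3-yl]-2-(4-methoxyphenyl)chroman-4-one
Product: 22 (2S,3S)-5,7-dihydroxy-3-[(2R,3S)-5,7-dihydroxy-2-(4-hydroxyphenyl)-4-oxochroman-3-yl]-2-(4-methoxyphenyl)chroman-4-one (CNP0196568.4)
Conditions: H2 (1 atm), Pd/C, EtOAc/MeOH, rt
Reagents that add atoms: none
Why: Neutral hydrogenolysis of the five benzyl ethers should leave the aryl methyl ether, both ketones and the cis C2/C3 pair intact; it is stopped at full debenzylation to avoid reductive opening of the pyranone C2–O bonds.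

Compound list

1 | 1-[2,4-bis(benzyloxy)-6-hydroxyphenyl]ethanone | CC(=O)c1c(O)cc(OCc2ccccc2)cc1OCc1ccccc1 | starting material
2 | ethyl bromoacetate | CCOC(=O)CBr | starting material
3 | ethyl 4-[2,4-bis(benzyloxy)-6-hydroxyphenyl]-4-oxobutanoate | CCOC(=O)CCC(=O)c1c(O)cc(OCc2ccccc2)cc1OCc1ccccc1 | intermediate
4 | 4-(benzyloxy)benzaldehyde | O=Cc1ccc(OCc2ccccc2)cc1 | starting material
5 | (E)-3-[2,4-bis(benzyloxy)-6-hydroxybenzoyl]-4-[4-(benzyloxy)phenyl]but-3-enoic acid (chalcone acid) | OC(=O)C/C(=C\c1ccc(OCc2ccccc2)cc1)C(=O)c1c(O)cc(OCc2ccccc2)cc1OCc1ccccc1 | intermediate (not isolated)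
6 | racemic trans-2-[5,7-bis(benzyloxy)-2-(4-benzyloxyphenyl)-4-oxochroman-3-yl]acetic acid (both enantiomers shown) | OC(=O)C[C@@H]1C(=O)c2c(OCc3ccccc3)cc(OCc3ccccc3)cc2O[C@H]1c1ccc(OCc2ccccc2)cc1.OC(=O)C[C@H]1C(=O)c2c(OCc3ccccc3)cc(OCc3ccccc3)cc2O[C@@H]1c1ccc(OCc2ccccc2)cc1 | intermediate
7 | 1-phenylethylamine (one enantiomer; amine stereochemistry not shown here or in 8) | CC(N)c1ccccc1 | starting material
8 | 1-phenylethylammonium 2-[(2R,3S)-5,7-bis(benzyloxy)-2-(4-benzyloxyphenyl)-4-oxochroman-3-yl]acetate | [O-]C(=O)C[C@@H]1C(=O)c2c(OCc3ccccc3)cc(OCc3ccccc3)cc2O[C@H]1c1ccc(OCc2ccccc2)cc1.CC([NH3+])c1ccccc1 | intermediate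
9 | 2-[(2R,3S)-5,7-bis(benzyloxy)-2-(4-benzyloxyphenyl)-4-oxochroman-3-yl]acetic acid | OC(=O)C[C@@H]1C(=O)c2c(OCc3ccccc3)cc(OCc3ccccc3)cc2O[C@H]1c1ccc(OCc2ccccc2)cc1 | intermediate (not isolated)
10 | 2-[(2R,3R,4R)-5,7-bis(benzyloxy)-2-(4-benzyloxyphenyl)-4-hydroxychroman-3-yl]acetic acid | OC(=O)C[C@@H]1[C@@H](O)c2c(OCc3ccccc3)cc(OCc3ccccc3)cc2O[C@H]1c1ccc(OCc2ccccc2)cc1 | intermediate (not isolated)
11 | (3aS,4R,9bR)-7,9-bis(benzyloxy)-4-(4-benzyloxyphenyl)-3a,9b-dihydro-4H-furo[3,2-c]chromen-2(3H)-one (trans-fused lactone) | O=C1C[C@@H]2[C@@H](O1)c1c(OCc3ccccc3)cc(OCc3ccccc3)cc1O[C@H]2c1ccc(OCc2ccccc2)cc1 | intermediate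
12 | 4-methoxybenzaldehyde | COc1ccc(C=O)cc1 | starting material
13 | lithium alkoxide of the 3-[hydroxy(4-methoxyphenyl)methyl] derivative of 11 (epimers at C3 and at the carbinol carbon) | O=C1C(C(O[Li])c2ccc(OC)cc2)[C@@H]2[C@@H](O1)c1c(OCc3ccccc3)cc(OCc3ccccc3)cc1O[C@H]2c1ccc(OCc2ccccc2)cc1 | intermediate (not isolated)
14 | methanesulfonate of the aldol adduct (same epimer mixture) | O=C1C(C(OS(C)(=O)=O)c2ccc(OC)cc2)[C@@H]2[C@@H](O1)c1c(OCc3ccccc3)cc(OCc3ccccc3)cc1O[C@H]2c1ccc(OCc2ccccc2)cc1 | intermediate (not isolated)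
15 | (3E,3aS,4R,9bR)-7,9-bis(benzyloxy)-4-(4-benzyloxyphenyl)-3-(4-methoxybenzylidene)-3a,9b-dihydro-4H-furo[3,2-c]chromen-2(3H)-one | O=C1/C(=C/c2ccc(OC)cc2)[C@@H]2[C@@H](O1)c1c(OCc3ccccc3)cc(OCc3ccccc3)cc1O[C@H]2c1ccc(OCc2ccccc2)cc1 | intermediate
16 | 3,5-bis(benzyloxy)phenol | Oc1cc(OCc2ccccc2)cc(OCc2ccccc2)c1 | starting material
17 | 2-bromo-3,5-bis(benzyloxy)phenol | Oc1cc(OCc2ccccc2)cc(OCc2ccccc2)c1Br | intermediate
18 | lithium 3,5-bis(benzyloxy)-2-lithiophenoxide | [Li]Oc1cc(OCc2ccccc2)cc(OCc2ccccc2)c1[Li] | intermediate (not isolated)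
19 | (E)-1-[2,4-bis(benzyloxy)-6-hydroxyphenyl]-2-[(2R,3R,4R)-5,7-bis(benzyloxy)-2-(4-benzyloxyphenyl)-4-hydroxychroman-3-yl]-3-(4-methoxyphenyl)prop-2-en-1-one | COc1ccc(/C=C(/C(=O)c2c(O)cc(OCc3ccccc3)cc2OCc2ccccc2)[C@@H]2[C@@H](O)c3c(OCc4ccccc4)cc(OCc4ccccc4)cc3O[C@H]2c2ccc(OCc3ccccc3)cc2)cc1 | intermediate (not isolated)
20 | (2S,3S)-5,7-bis(benzyloxy)-3-[(2R,3R,4R)-5,7-bis(benzyloxy)-2-(4-benzyloxyphenyl)-4-hydroxychroman-3-yl]-2-(4-methoxyphenyl)chroman-4-one | COc1ccc([C@H]2Oc3cc(OCc4ccccc4)cc(OCc4ccccc4)c3C(=O)[C@H]2[C@@H]2[C@@H](O)c3c(OCc4ccccc4)cc(OCc4ccccc4)cc3O[C@H]2c2ccc(OCc3ccccc3)cc2)cc1 | intermediate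
21 | (2S,3S)-5,7-bis(benzyloxy)-3-[(2R,3S)-5,7-bis(benzyloxy)-2-(4-benzyloxyphenyl)-4-oxochroman-3-yl]-2-(4-methoxyphenyl)chroman-4-one | COc1ccc([C@H]2Oc3cc(OCc4ccccc4)cc(OCc4ccccc4)c3C(=O)[C@H]2[C@@H]2C(=O)c3c(OCc4ccccc4)cc(OCc4ccccc4)cc3O[C@H]2c2ccc(OCc3ccccc3)cc2)cc1 | intermediate
22 | (2S,3S)-5,7-dihydroxy-3-[(2R,3S)-5,7-dihydroxy-2-(4-hydroxyphenyl)-4-oxochroman-3-yl]-2-(4-methoxyphenyl)chroman-4-one | COc1ccc([C@H]2Oc3cc(O)cc(O)c3C(=O)[C@H]2[C@@H]2C(=O)c3c(O)cc(O)cc3O[C@H]2c2ccc(O)cc2)cc1 | target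

Total step count: 9. Longest linear sequence: 8 (steps 1–5 and 7–9; step 6 is the side branch).

Steps most likely to fail

1. Step 7. The aryllithium may deprotonate the γ-position (C3a–H) of the arylidene lactone instead of adding to its carbonyl. The ring closure and protonation may also take the wrong face with respect to C3'', or the kinetic cis pair may drift to trans under the base. The fallback is stepwise and catalyst-controlled. Lactone 15 is opened with Me(MeO)NH·HCl and iPrMgCl to the hydroxy N-methoxy-N-methylamide F1. The alcohol is silylated (TBSOTf, 2,6-lutidine) to the silyl ether F2. Aryllithium 18, made from 17 as in step 7, is acylated by F2 to give the isolated silylated 2-hydroxyaryl enone F3. F3 is cyclised in toluene at low temperature with a cinchona alkaloid base (quinine or quinidine, whichever matches the 2S sense in a test run) to the silylated flavanone F4; this is a known enantioselective, cis-selective oxa-Michael closure of ortho-hydroxyaryl α-substituted enones. HF·pyridine then gives 20, where the route is rejoined.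

2. Step 2. The condensation may stall through deprotonation at the ester methylene, retro-aldol reaction or self-condensation of 3. The fallback makes the aryl–acyl bond last. Stobbe condensation of aldehyde 4 with diethyl succinate (KOtBu, tBuOH) gives the half-ester F5. Its lithium carboxylate is treated with aryllithium 18 (from 17), which is acylated by the conjugated ester and gives chalcone acid 5 directly. The acetate-buffered ring closure of step 2 then gives 6.

3. Step 3. The two diastereomeric salts may co-crystallise or fail to crystallise. The fallback is a covalent resolution whose auxiliary is released by the next ring closure. Racemic 6 is esterified with (R)-pantolactone (EDC, DMAP) and the diastereomeric esters are separated by chromatography or crystallisation to give the (2R,3S) pantolactone ester F6. NaBH4 reduction gives the hydroxy ester F7. Warming F7 with DMAP in toluene closes the lactone with loss of pantolactone and gives 11, where the route is rejoined.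

Further compounds

F1 | step 7 | (E)-2-[(2R,3R,4R)-5,7-bis(benzyloxy)-2-(4-benzyloxyphenyl)-4-hydroxychroman-3-yl]-N-methoxy-3-(4-methoxyphenyl)-N-methylprop-2-enamide | CON(C)C(=O)/C(=C/c1ccc(OC)cc1)[C@@H]1[C@@H](O)c2c(OCc3ccccc3)cc(OCc3ccccc3)cc2O[C@H]1c1ccc(OCc2ccccc2)cc1
F2 | step 7 | 4-O-tert-butyldimethylsilyl ether of F1 | CON(C)C(=O)/C(=C/c1ccc(OC)cc1)[C@@H]1[C@@H](O[Si](C)(C)C(C)(C)C)c2c(OCc3ccccc3)cc(OCc3ccccc3)cc2O[C@H]1c1ccc(OCc2ccccc2)cc1
F3 | step 7 | 4''-O-tert-butyldimethylsilyl ether of hydroxy enone 19 | COc1ccc(/C=C(/C(=O)c2c(O)cc(OCc3ccccc3)cc2OCc2ccccc2)[C@@H]2[C@@H](O[Si](C)(C)C(C)(C)C)c3c(OCc4ccccc4)cc(OCc4ccccc4)cc3O[C@H]2c2ccc(OCc3ccccc3)cc2)cc1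
F4 | step 7 | 4''-O-tert-butyldimethylsilyl ether of 20 | COc1ccc([C@H]2Oc3cc(OCc4ccccc4)cc(OCc4ccccc4)c3C(=O)[C@H]2[C@@H]2[C@@H](O[Si](C)(C)C(C)(C)C)c3c(OCc4ccccc4)cc(OCc4ccccc4)cc3O[C@H]2c2ccc(OCc3ccccc3)cc2)cc1
F5 | step 2 | (E)-4-[4-(benzyloxy)phenyl]-3-(ethoxycarbonyl)but-3-enoic acid | CCOC(=O)/C(CC(=O)O)=C/c1ccc(OCc2ccccc2)cc1
F6 | step 3 | (3R)-4,4-dimethyl-2-oxooxolan-3-yl 2-[(2R,3S)-5,7-bis(benzyloxy)-2-(4-benzyloxyphenyl)-4-oxochroman-3-yl]acetate | CC1(C)COC(=O)[C@@H]1OC(=O)C[C@@H]1C(=O)c2c(OCc3ccccc3)cc(OCc3ccccc3)cc2O[C@H]1c1ccc(OCc2ccccc2)cc1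
F7 | step 3 | (3R)-4,4-dimethyl-2-oxooxolan-3-yl 2-[(2R,3R,4R)-5,7-bis(benzyloxy)-2-(4-benzyloxyphenyl)-4-hydroxychroman-3-yl]acetate | CC1(C)COC(=O)[C@@H]1OC(=O)C[C@@H]1[C@@H](O)c2c(OCc3ccccc3)cc(OCc3ccccc3)cc2O[C@H]1c1ccc(OCc2ccccc2)cc1
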